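Per mol% of free catalyst is how I would reckon the quick number you asked for, and this is what I have in front of me.

all flasks: left-handed substrate 1.4 M; right-handed substrate 1.4 M

| run | reagent | free catalyst | remark | time |
|---|---|---|---|---|
| summer | 1.1 equiv | 0.69 mol% | run made earlier |  |
| noon | 1.1 equiv | 1.5 mol% | run made earlier |  |
| spring | 1.1 equiv | 2 mol% | run made earlier |  |
| gamma | 1.10 equiv | 0.85 mol% |  | 40 h |
| alpha | 1.10 equiv | 2.5 mol% |  | 40 h |

| run | time / h | right-handed substrate / % | left-handed substrate / % | left-handed product / % |
|---|---|---|---|---|
| summer | 2.00 | 46 | 39 | 8 |
| summer | 5.00 | 50 | 35 | 12 |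
| summer | 10.0 | 49 | 38 | 15 |
| summer | 15.0 | 51 | 34 | 11 |
| summer | 20.0 | 51 | 33 | 14 |
| noon | 4.00 | 48 | 28 | 21 |
| noon | 8.00 | 51 | 27 | 23 |
| noon | 12.0 | 49 | 30 | 24 |
| noon | 15.0 | 51 | 27 | 28 |
| noon | 20.0 | 50 | 30 | 19 |
| spring | 1.50 | 53 | 32 | 22 |
| spring | 3.00 | 50 | 27 | 25 |
| spring | 6.00 | 50 | 24 | 27 |
| spring | 10.0 | 50 | 26 | 30 |
| spring | 20.0 | 51 | 23 | 26 |

(standard deviation of a reading: 2 percentage points)

- free catalyst is single-handed; left-handed substrate and right-handed substrate are mirror images of each other, charged as a racemate, each of them at the stated concentration
- an excess is the difference of the two amounts in percent of their sum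
- an excess is below zero if the other one leads

- which of the two ends with the higher excess of right-handed substrate over left-handed substrate among what is left of the two ("neither" if they lie within 2 percentage points) (gamma / alpha / neither)
- excess of right-handed substrate over left-handed substrate among what is left of the two at the end, gamma
- excess of right-handed substrate over left-handed substrate among what is left of the two at the end, alpha

This is a kinetic resolution: the right-handed substrate stays near its starting level, while the left-handed substrate falls and then stands still, in the noon run at 28 % after 4.00 h and 30 % after 20.0 h, against a scatter of 2 percentage points. The charge holds 1.1 equiv of reagent to the left-handed substrate, so I take it that the catalyst is dying rather than the reagent failing. Suppose the left-handed substrate goes at a rate proportional to itself, the reagent and the catalyst, that the catalyst dies at a rate proportional to itself, and that the reagent may be treated as equal in amount to the left-handed substrate. Dividing the first rate by the second removes time, and what remains says that, once the catalyst has died and with the charges of substrate and reagent held as they are here, the charged amount of left-handed substrate over the amount left, minus one, which I call the gain, grows in step with the loading. On the level part of each run, from 10.0 h in summer, from 4.00 h at noon and from 6.00 h in spring, the gain over the loading, counted as a plain fraction of the left-handed substrate charged and not in mol%, reads 62.1, 50.7 and 52.7, and I take their mean, 55.2, as the capacity, the gain per unit of loading. For gamma that leaves left-handed substrate at 34.0 % of the two charged and an excess of 19.0 %, and for alpha 21.0 % and 40.8 %, so I say alpha.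

Your forecast also says alpha, with 19 % and 43 %, on the ground that “So the catalyst dies, and the final conversion is set by loading, not time”; my gamma agrees with it, and my alpha lies 2.2 points lower.

The flask gives alpha, with 19.8 % for gamma and 43.0 % for alpha, and after 40.0 h gamma holds 95.8 % of its catalyst as spent catalyst, 4.06 % as dormant form and 0.101 % as free catalyst.

    reagent → decomposition product (k = 1.16 × 10⁻⁷ s⁻¹)
    reagent + free catalyst + right-handed substrate → free catalyst + right-handed product (k = 2.25 × 10⁻⁵ L² mol⁻² s⁻¹)
    free catalyst ⇌ dormant form (K = 2.57, k = 8.58 × 10⁻⁶ s⁻¹)
    free catalyst → spent catalyst (k = 1.29 × 10⁻⁴ s⁻¹)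
    reagent + free catalyst + left-handed substrate → free catalyst + left-handed product (k = 0.00359 L² mol⁻² s⁻¹)

The neighbouring flask is gamma with 3.4 mol% of free catalyst, where the capacity gives a gain of 1.88, so left-handed substrate at 17.4 % and an excess of 48.4 %; that flask ends with 16.0 % of left-handed substrate and an excess of 51.2 %.

The readings stem from a simulated flask with made-up constants, noise included.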